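**Retrosynthetic overview**

1. The target comes from its 5,7-bis(MOM) ether. Ring C is closed last at C3=C4 by enol-ether ring-closing metathesis between a silyl enol ether (made from the ring A acetyl group, which supplies C4) and the vinyl group on C2.
2. The strategy rests on C2, the only stereocentre: a secondary benzylic carbon that carries ring B and is bonded to the aryl ether oxygen O1. The O1–C2 bond is the single link between the ring A half and the ring B half, and it is made by iridium-catalysed enantioselective allylic etherification of a phenoxide (no ring closes in that step).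
3. Ring A half: phloroacetophenone, C-diprenylation, then bis-MOM protection that leaves the one chelated hydroxyl free. Ring B half: 4-hydroxybenzaldehyde to the 2,2-dimethylchromene aldehyde, then enoate, allylic alcohol and methyl carbonate.
4. Ring order: ring A is bought; the dimethylpyran ring fused to ring B is formed first (step 4); ring C is formed last (step 10).

Key step: step 8

Remark on the chemistry: the (Sa,Sc,Sc) phosphoramidite is assigned as the ligand that delivers the (S)-ether by analogy with the parent cinnamyl carbonate/aryloxide reaction. The first sample is to be checked by chiral HPLC and by correlation at the flavanone stage; if the sense is the opposite, the mirror-image ligand is used and nothing else changes.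

**Route**

Step 1
Reactants: 1 phloroacetophenone; 2 prenyl bromide (2.2 equiv)
Product: 3 1-[2,4,6-trihydroxy-3,5-bis(3-methylbut-2-en-1-yl)phenyl]ethanone
Conditions: 10% aq. KOH, 0 °C → rt; chromatography
Reagents that add atoms: none
Why: Phenolate C-alkylation of the acylphloroglucinol in water, where hydrogen bonding to oxygen favours attack through the two equivalent ring carbons, should give the 3,5-diprenyl compound, separable from mono- and over-alkylated material.

Step 2
Reactants: 3 diprenylphloroacetophenone
Product: 4 1-[2-hydroxy-4,6-bis(methoxymethoxy)-3,5-bis(3-methylbut-2-en-1-yl)phenyl]ethanone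
Conditions: MOMCl (2.2 equiv), i-Pr2NEt, CH2Cl2, 0 °C → rt
Reagents that add atoms: chloromethyl methyl ether (MOMCl), COCCl
Why: Williamson-type acetal etherification stops at the bis-MOM stage because the last hydroxyl is hydrogen-bonded to the acetyl carbonyl, and the 2- and 6-hydroxyls are equivalent so one isomer results.

Step 3
Reactants: 5 4-hydroxybenzaldehyde; 6 3-chloro-3-methylbut-1-yne
Product: 7 4-[(2-methylbut-3-yn-2-yl)oxy]benzaldehyde
Conditions: DBU, CuCl2 (cat.), MeCN, 0 °C → rt
Reagents that add atoms: none
Why: Copper-catalysed propargylic etherification of a phenol with a tertiary propargylic chloride is the standard entry to aryl 1,1-dimethylpropargyl ethers.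

Step 4
Reactants: 7 aryl 1,1-dimethylpropargyl ether
Product: 8 2,2-dimethyl-2H-chromene-6-carbaldehyde
Conditions: N,N-diethylaniline, 190 °C
Reagents that add atoms: none
Why: Thermal aryl propargyl ether Claisen rearrangement to the ortho-allenyl phenol, followed by 1,5-hydrogen shift and oxa-6π electrocyclisation, gives the 2,2-dimethyl-2H-chromene, and the two ortho positions are equivalent.

Step 5
Reactants: 8 chromene aldehyde; 9 triethyl phosphonoacetate
Product: 10 ethyl (E)-3-(2,2-dimethyl-2H-chromen-6-yl)prop-2-enoate
Conditions: NaH, THF, 0 °C → rt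
Reagents that add atoms: none
Why: Horner–Wadsworth–Emmons olefination of an aryl aldehyde with a stabilised phosphonate should give the (E)-enoate.

Step 6
Reactants: 10 (E)-enoate
Product: 11 (E)-3-(2,2-dimethyl-2H-chromen-6-yl)prop-2-en-1-ol
Conditions: i-Bu2AlH (2.2 equiv), CH2Cl2, −78 °C; aq. potassium sodium tartrate work-up
Reagents that add atoms: none
Why: 1,2-Reduction of the conjugated ester by the aluminium hydride at low temperature gives the allylic alcohol and leaves both alkenes untouched.

Step 7
Reactants: 11 allylic alcohol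
Product: 12 (E)-3-(2,2-dimethyl-2H-chromen-6-yl)allyl methyl carbonate
Conditions: ClCO2Me, pyridine, CH2Cl2, 0 °C
Reagents that add atoms: methyl chloroformate, COC(=O)Cl
Why: Acylation of a primary allylic alcohol with a chloroformate gives the linear carbonate needed as the allyl donor.

Step 8
Reactants: 4 bis-MOM diprenyl phenol (1.3 equiv); 12 cinnamyl-type methyl carbonate (1.0 equiv)
Product: 14 (S)-branched aryl allyl ether 1-[2-{[(1S)-1-(2,2-dimethyl-2H-chromen-6-yl)prop-2-en-1-yl]oxy}-4,6-bis(methoxymethoxy)-3,5-diprenylphenyl]ethanone, via sodium aryloxide 13 (not isolated)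
Conditions: NaH (1.3 equiv), THF, 0 °C → rt; [Ir(cod)Cl]2 (2 mol%), (Sa,Sc,Sc)-BINOL-derived N,N-bis(1-phenylethyl)phosphoramidite (4 mol%), pre-activated with n-PrNH2 (THF, 50 °C, then evaporated); 12, THF, 50 °C; filtration through Et3N-deactivated silica
Reagents that add atoms: none
Why: The cyclometalated complex of monovalent iridium formed from [Ir(cod)Cl]2, the phosphoramidite and propylamine ionises carbonate 12 to an allyl complex of trivalent iridium, and aryloxide 13 attacks the chromenyl-bearing allyl terminus on the face away from the metal to form O1–C2, while methyl carbonate leaves as CO2 and methoxide. The closest known reaction is the iridium–phosphoramidite branched-selective enantioselective allylic etherification of alkali aryloxides with cinnamyl carbonates, which tolerates ortho-substituted aryloxides. No ring is closed: the step is an intermolecular union of the ring A half with the ring B half. The C2 configuration is set by the ligand alone, which fixes the face of the allyl terminus that is open to attack, the (Sa,Sc,Sc) ligand being chosen for the (S)-ether; both partners are achiral, so there is no mismatch. The step needs branched over linear regioselectivity, secured by the catalyst and helped by the para-alkoxyaryl group that stabilises positive charge at the attacked terminus, and O- over C-allylation, secured by ring A having no unsubstituted carbon, which also blocks a later aromatic Claisen shift. The aryloxide is chelated to the acetyl group and flanked on both sides, so the reaction is run with excess 13 and stopped at full conversion, before the para-alkoxybenzylic ether product can re-ionise at iridium.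

Step 9
Reactants: 14 (S)-branched aryl allyl ether
Product: 16 tert-butyldimethylsilyl enol ether of 14, via potassium enolate 15 (not isolated)
Conditions: KN(SiMe3)2 (1.1 equiv), THF, −78 °C; TBSCl (1.3 equiv), −78 → 0 °C; used after filtration through Et3N-deactivated silica
Reagents that add atoms: tert-butyldimethylsilyl chloride (TBSCl), CC(C)(C)[Si](C)(C)Cl
Why: Kinetic deprotonation of the methyl ketone, the only acidic C–H in 14, by the hindered amide base and O-silylation of the potassium enolate (silyl enol ether formation) leave the C2–H and its configuration untouched.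

Step 10
Reactants: 16 silyl enol ether
Product: 18 (2S)-2-(2,2-dimethyl-2H-chromen-6-yl)-5,7-bis(methoxymethoxy)-6,8-bis(3-methylbut-2-en-1-yl)chroman-4-one, via 4-silyloxy-2H-chromene 17 (not isolated)
Conditions: second-generation Hoveyda–Grubbs catalyst RuCl2(=CH-C6H4-2-O-i-Pr)(SIMes) (10 mol%), toluene (0.005 M), 70 °C, argon sparge; then 1 M aq. HCl, THF, 0 °C
Reagents that add atoms: none
Why: In this enol ether–olefin ring-closing metathesis the ruthenium alkylidene loads at the only monosubstituted alkene (the C2 vinyl group) and closes the six-membered ring C onto the 1,1-disubstituted silyl enol ether to form C3=C4 with loss of ethylene, which should be faster than seven-membered closure onto the trisubstituted C8 prenyl olefin, and dilute acid then protonates C3 of the enol ether without forming an enolate, so ring C is not opened and C2 keeps its configuration.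

Step 11
Reactants: 18 (S)-bis-MOM flavanone
Product: 19 (2S)-2-(2,2-dimethyl-2H-chromen-6-yl)-5,7-dihydroxy-6,8-bis(3-methylbut-2-en-1-yl)chroman-4-one (target CNP0188949.1)
Conditions: 3 M aq. HCl, MeOH/THF, 40 °C, short reaction time
Reagents that add atoms: none
Why: Acid-catalysed acetal solvolysis (MOM ether cleavage) in methanol frees the 5- and 7-hydroxyls as dimethoxymethane is lost, and the low temperature and short time are chosen so that the prenyl groups do not cyclise onto the new phenols and ring C does not open at C2.

**Compound list**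

1 | phloroacetophenone (2,4,6-trihydroxyacetophenone) | CC(=O)c1c(O)cc(O)cc1O | starting material
2 | prenyl bromide | CC(C)=CCBr | starting material
3 | 1-[2,4,6-trihydroxy-3,5-bis(3-methylbut-2-en-1-yl)phenyl]ethanone | CC(=O)c1c(O)c(CC=C(C)C)c(O)c(CC=C(C)C)c1O | intermediate
4 | 1-[2-hydroxy-4,6-bis(methoxymethoxy)-3,5-bis(3-methylbut-2-en-1-yl)phenyl]ethanone | CC(=O)c1c(O)c(CC=C(C)C)c(OCOC)c(CC=C(C)C)c1OCOC | intermediate
5 | 4-hydroxybenzaldehyde | O=Cc1ccc(O)cc1 | starting material
6 | 3-chloro-3-methylbut-1-yne | CC(C)(Cl)C#C | starting material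
7 | 4-[(2-methylbut-3-yn-2-yl)oxy]benzaldehyde | O=Cc1ccc(OC(C)(C)C#C)cc1 | intermediate
8 | 2,2-dimethyl-2H-chromene-6-carbaldehyde | O=Cc1ccc2c(c1)C=CC(C)(C)O2 | intermediate
9 | triethyl phosphonoacetate | CCOC(=O)CP(=O)(OCC)OCC | starting material
10 | ethyl (E)-3-(2,2-dimethyl-2H-chromen-6-yl)prop-2-enoate | CCOC(=O)/C=C/c1ccc2c(c1)C=CC(C)(C)O2 | intermediate
11 | (E)-3-(2,2-dimethyl-2H-chromen-6-yl)prop-2-en-1-ol | OC/C=C/c1ccc2c(c1)C=CC(C)(C)O2 | intermediate
12 | (E)-3-(2,2-dimethyl-2H-chromen-6-yl)allyl methyl carbonate | COC(=O)OC/C=C/c1ccc2c(c1)C=CC(C)(C)O2 | intermediate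
13 | sodium 2-acetyl-3,5-bis(methoxymethoxy)-4,6-bis(3-methylbut-2-en-1-yl)phenolate | CC(=O)c1c([O-])c(CC=C(C)C)c(OCOC)c(CC=C(C)C)c1OCOC.[Na+] | intermediate
14 | 1-[2-{[(1S)-1-(2,2-dimethyl-2H-chromen-6-yl)prop-2-en-1-yl]oxy}-4,6-bis(methoxymethoxy)-3,5-bis(3-methylbut-2-en-1-yl)phenyl]ethanone | CC(=O)c1c(O[C@@H](C=C)c2ccc3c(c2)C=CC(C)(C)O3)c(CC=C(C)C)c(OCOC)c(CC=C(C)C)c1OCOC | intermediate
15 | potassium enolate of 14 | C=C([O-])c1c(O[C@@H](C=C)c2ccc3c(c2)C=CC(C)(C)O3)c(CC=C(C)C)c(OCOC)c(CC=C(C)C)c1OCOC.[K+] | intermediate
16 | tert-butyldimethylsilyl enol ether of 14 (1-aryl-1-silyloxyethene) | C=C(O[Si](C)(C)C(C)(C)C)c1c(O[C@@H](C=C)c2ccc3c(c2)C=CC(C)(C)O3)c(CC=C(C)C)c(OCOC)c(CC=C(C)C)c1OCOC | intermediate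
17 | (2S)-4-(tert-butyldimethylsilyloxy)-2-(2,2-dimethyl-2H-chromen-6-yl)-5,7-bis(methoxymethoxy)-6,8-bis(3-methylbut-2-en-1-yl)-2H-chromene | CC(C)=CCc1c(OCOC)c(CC=C(C)C)c2c(c1OCOC)C(O[Si](C)(C)C(C)(C)C)=C[C@@H](c1ccc3c(c1)C=CC(C)(C)O3)O2 | intermediate
18 | (2S)-2-(2,2-dimethyl-2H-chromen-6-yl)-5,7-bis(methoxymethoxy)-6,8-bis(3-methylbut-2-en-1-yl)chroman-4-one | CC(C)=CCc1c(OCOC)c(CC=C(C)C)c2c(c1OCOC)C(=O)C[C@@H](c1ccc3c(c1)C=CC(C)(C)O3)O2 | intermediate
19 | (2S)-2-(2,2-dimethyl-2H-chromen-6-yl)-5,7-dihydroxy-6,8-bis(3-methylbut-2-en-1-yl)chroman-4-one | CC(C)=CCc1c(O)c(CC=C(C)C)c2c(c1O)C(=O)C[C@@H](c1ccc3c(c1)C=CC(C)(C)O3)O2 | target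

**Step count**

Total: 11 steps. Longest linear sequence: 9 steps (steps 3 to 11, from 4-hydroxybenzaldehyde). The ring A branch (steps 1 and 2) joins at step 8.

**Steps most likely to fail**

1. Step 8 (key step). The chelated, doubly flanked aryloxide may attack the allyl–iridium intermediate too slowly. The intermediate would then be diverted to the linear ether or captured by methoxide, and the branched product could re-ionise, with loss of regio- and enantiopurity. The fallback sets out from aldehyde 8 and aryloxide 13 and comes back at 14; it takes the C2 configuration from a resolved alcohol instead of from the catalyst. Addition of CH2=CHMgBr to 8 (THF, 0 °C) should give racemic 1-(2,2-dimethyl-2H-chromen-6-yl)prop-2-en-1-ol F1. Lipase resolution (Candida antarctica lipase B, vinyl acetate) acylates the (R)-enantiomer and leaves (S)-1-(2,2-dimethyl-2H-chromen-6-yl)prop-2-en-1-ol F2. n-BuLi then ClCO2Me at −78 °C gives (S)-1-(2,2-dimethyl-2H-chromen-6-yl)allyl methyl carbonate F3, used at once. Enantiospecific allylic etherification of 13 catalysed by RhCl(PPh3)3 with P(OMe)3 (THF, 0 °C → rt) proceeds with net retention at the carbon that carried the leaving group and is known for ortho-disubstituted aryloxides; it should give 14.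

2. Step 10. The ruthenium alkylidene formed at the C2 vinyl group may close a seven-membered ring onto the neighbouring C8 prenyl olefin with loss of isobutene, or engage the prenyl groups in cross metathesis, instead of reacting with the hindered silyl enol ether. The fallback sets out from 4 and 8 and comes back at 18; it gives up the metathesis and closes ring C at O1–C2 by oxa-Michael addition. Claisen–Schmidt condensation (KOH, EtOH/H2O, rt) should give (E)-1-[2-hydroxy-4,6-bis(methoxymethoxy)-3,5-diprenylphenyl]-3-(2,2-dimethyl-2H-chromen-6-yl)prop-2-en-1-one F4. Sodium acetate (NaOAc) in refluxing EtOH cyclises it to racemic 2-(2,2-dimethyl-2H-chromen-6-yl)-5,7-bis(methoxymethoxy)-6,8-diprenylchroman-4-one F5. Preparative chiral HPLC on a polysaccharide carbamate phase separates the (S)-enantiomer, which is 18.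

3. Step 11. Acid may cyclise the prenyl groups onto the freed neighbouring phenols to give dimethylchromans, open ring C at the para-alkoxybenzylic C2 with loss of configuration, or add to the chromene double bond. The fallback sets out from 18 and comes back at 19; it replaces Brønsted-acid solvolysis by a non-acidic acetal exchange. Me3SiOTf with 2,2'-bipyridyl (CH2Cl2, 0 °C) converts both aryl MOM ethers into aryl trimethylsilyl ethers, giving (2S)-2-(2,2-dimethyl-2H-chromen-6-yl)-6,8-diprenyl-5,7-bis(trimethylsilyloxy)chroman-4-one F6. Water at rt then hydrolyses the silyl ethers to 19.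

**Further compounds**

F1 | step 8 | racemic 1-(2,2-dimethyl-2H-chromen-6-yl)prop-2-en-1-ol | C=CC(O)c1ccc2c(c1)C=CC(C)(C)O2
F2 | step 8 | (S)-1-(2,2-dimethyl-2H-chromen-6-yl)prop-2-en-1-ol | C=C[C@H](O)c1ccc2c(c1)C=CC(C)(C)O2
F3 | step 8 | (S)-1-(2,2-dimethyl-2H-chromen-6-yl)allyl methyl carbonate | C=C[C@H](OC(=O)OC)c1ccc2c(c1)C=CC(C)(C)O2
F4 | step 10 | (E)-1-[2-hydroxy-4,6-bis(methoxymethoxy)-3,5-bis(3-methylbut-2-en-1-yl)phenyl]-3-(2,2-dimethyl-2H-chromen-6-yl)prop-2-en-1-one | CC(C)=CCc1c(O)c(C(=O)/C=C/c2ccc3c(c2)C=CC(C)(C)O3)c(OCOC)c(CC=C(C)C)c1OCOC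
F5 | step 10 | racemic 2-(2,2-dimethyl-2H-chromen-6-yl)-5,7-bis(methoxymethoxy)-6,8-bis(3-methylbut-2-en-1-yl)chroman-4-one | CC(C)=CCc1c(OCOC)c(CC=C(C)C)c2c(c1OCOC)C(=O)CC(c1ccc3c(c1)C=CC(C)(C)O3)O2
F6 | step 11 | (2S)-2-(2,2-dimethyl-2H-chromen-6-yl)-6,8-bis(3-methylbut-2-en-1-yl)-5,7-bis(trimethylsilyloxy)chroman-4-one | CC(C)=CCc1c(O[Si](C)(C)C)c(CC=C(C)C)c2c(c1O[Si](C)(C)C)C(=O)C[C@@H](c1ccc3c(c1)C=CC(C)(C)O3)O2
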